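**Plan**

- Locants: C1 is the methyl-bearing fusion carbon; C2 (angelate), C3, C4 (carbinol with i-Pr) and C5 (fusion CH) complete five-membered ring A; C6 (anisoate), C7, C8(CH3)=C9 and C10 complete seven-membered ring B. With C2 as a ketone, C4(OH)–C3H2–C2(=O) in ring A is an aldol pattern.
- Cuts, in order: the two ester C–O bonds and the C2–H bond; C3–C4 (retro-aldol, giving a 1,4-diketone on ring B); C8=C9 (olefin metathesis); the C4–isopropyl bond; C1–C5 (ester enolate Claisen); last, the ester link between a C7 hydroxy ester and a C7 dienol.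
- Forward: the chain is joined by transesterification and rearranged (C1–C5), the acid becomes the isopropyl ketone, ring B closes by metathesis, the vinyl group is oxidised, and ring A closes last by the aldol addition; a reduction and two acylations finish.
- Stereochemistry: C6 comes from ethyl (3R)-4-chloro-3-hydroxybutanoate; C5 and C1 from the chelated dianion Claisen (anti to the C6 oxygen, chair, E-olefin); C4 from C5 in the aldol; C2 from hydride attack opposite the angular methyl.

Key step: step 10

Remark: pent-1-en-4-yne is taken as a catalogue compound, and the locants C1–C10 of the plan are used for all intermediates.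

**Route**

Step 1
Reactants: 1 ethyl (3R)-4-chloro-3-hydroxybutanoate
Product: 2 ethyl 2-[(2R)-oxiran-2-yl]acetate
Conditions: Ag2O (1.2 equiv), 1,2-dimethoxyethane, 80 °C
Reagents that add atoms: none
Why: Halohydrin-to-epoxide closure (intramolecular Williamson etherification) driven by the halophilic, non-basic Ag2O, which should spare the base-sensitive β,γ-epoxy ester; the C–O bond at the stereocentre is not touched, so the future C6 keeps its configuration.

Step 2
Reactants: 2 ethyl 2-[(2R)-oxiran-2-yl]acetate; 3 isopropenylmagnesium bromide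
Product: 4 ethyl (3S)-3-hydroxy-5-methylhex-5-enoate
Conditions: CuI (10 mol%), THF, −40 °C; aq. NH4Cl
Reagents that add atoms: none
Why: Copper-catalysed Grignard opening of a terminal epoxide at its CH2 terminus, at −40 °C faster than attack on the ester or α-deprotonation; the carbinol centre is unchanged in space (the descriptor becomes S only through the priority change) and becomes C6.

Step 3
Reactants: 5 pent-1-en-4-yne
Product: 7 (2E)-3-methylhexa-2,5-dien-1-ol, via alkenylalane 6 (not isolated)
Conditions: AlMe3 (2 equiv), Cp2ZrCl2 (20 mol%), CH2Cl2, 0 → 23 °C; n-BuLi, THF, −78 °C; (CH2O)n, 23 °C; aq. HCl, 0 °C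
Reagents that add atoms: trimethylaluminium C[Al](C)C; formaldehyde (from paraformaldehyde) C=O
Why: Zirconium-catalysed methylalumination of a terminal alkyne (Negishi carboalumination), a syn addition that puts methyl on the internal carbon and is much faster than attack on the monosubstituted olefin, followed by hydroxymethylation of the alkenylalanate with retention, so the allyl arm and CH2OH end up trans (2E).

Step 4
Reactants: 4 ethyl (3S)-3-hydroxy-5-methylhex-5-enoate; 7 (2E)-3-methylhexa-2,5-dien-1-ol
Product: 8 (2E)-3-methylhexa-2,5-dien-1-yl (3S)-3-hydroxy-5-methylhex-5-enoate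
Conditions: Ti(OEt)4 (20 mol%), toluene, 100 °C, EtOH distilled off
Reagents that add atoms: none
Why: Titanate-mediated transesterification under neutral conditions, in which the primary allylic alcohol exchanges far faster than the secondary hydroxyl of 4, and neither dehydration nor retro-aldol cleavage of the β-hydroxy ester is expected.

Step 5
Reactants: 8 (2E)-3-methylhexa-2,5-dien-1-yl (3S)-3-hydroxy-5-methylhex-5-enoate
Product: 10 (2S,3S)-3-hydroxy-5-methyl-2-[(3S)-3-methylhexa-1,5-dien-3-yl]hex-5-enoic acid, via dilithium alkoxide enolate 9 (not isolated)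
Conditions: LiN(i-Pr)2 (2.1 equiv), THF, −78 → 23 °C; aq. HCl to pH 3, 0 °C
Reagents that add atoms: none
Why: Ireland–Claisen [3,3] rearrangement of a β-hydroxy ester dianion: the lithium chelate between alkoxide and enolate oxygen fixes the enolate with C6 cis to O–Li and, as in Fráter–Seebach alkylation, directs the allyl terminus to the face anti to the C7 arm (anti 2-alkyl-3-hydroxy acid, C5), while a chair with the E-olefin (C10 arm equatorial, methyl axial) sets quaternary C1 relative to C5; the β-oxide cannot be eliminated.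

Step 6
Reactants: 10 (2S,3S)-3-hydroxy-5-methyl-2-[(3S)-3-methylhexa-1,5-dien-3-yl]hex-5-enoic acid
Product: 12 (2S,3S)-3-[(tert-butyldimethylsilyl)oxy]-5-methyl-2-[(3S)-3-methylhexa-1,5-dien-3-yl]hex-5-enoic acid, via silyl ester 11 (not isolated)
Conditions: t-BuMe2SiOTf (2.5 equiv), 2,6-lutidine, CH2Cl2, 0 °C; then AcOH/THF/H2O, 23 °C
Reagents that add atoms: tert-butyldimethylsilyl trifluoromethanesulfonate CC(C)(C)[Si](C)(C)OS(=O)(=O)C(F)(F)F
Why: Silyl triflate/2,6-lutidine silylation covers both the hindered secondary hydroxyl and the acid, and mild aqueous acid then hydrolyses only the far more labile silyl ester.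

Step 7
Reactants: 12 (2S,3S)-3-[(tert-butyldimethylsilyl)oxy]-5-methyl-2-[(3S)-3-methylhexa-1,5-dien-3-yl]hex-5-enoic acid; 13 isopropylmagnesium chloride
Product: 15 (4S,5S)-5-[(tert-butyldimethylsilyl)oxy]-2,7-dimethyl-4-[(3S)-3-methylhexa-1,5-dien-3-yl]oct-7-en-3-one, via acid chloride 14 (not isolated)
Conditions: Me2C=C(Cl)NMe2, CH2Cl2, 0 → 23 °C; then 13 (1.2 equiv), Fe(acac)3 (5 mol%), THF, −78 °C
Reagents that add atoms: none
Why: Neutral conversion of the acid into its chloride with an α-chloroenamine, then iron-catalysed acylation of the acid chloride by the alkyl Grignard reagent, which at −78 °C should be faster than addition to the ketone formed, than olefin carbometalation and than ketene formation, so C5 should keep its configuration.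

Step 8
Reactants: 15 (4S,5S)-5-[(tert-butyldimethylsilyl)oxy]-2,7-dimethyl-4-[(3S)-3-methylhexa-1,5-dien-3-yl]oct-7-en-3-one
Product: 16 1-[(1S,2S,7S)-7-[(tert-butyldimethylsilyl)oxy]-2-ethenyl-2,5-dimethylcyclohept-4-en-1-yl]-2-methylpropan-1-one
Conditions: (H2IMes)(PCy3)Cl2Ru=CHPh (second-generation Grubbs catalyst, 5 mol%), CH2Cl2 (2 mM), 40 °C
Reagents that add atoms: none
Why: Ring-closing olefin metathesis: the ruthenium carbene forms at the unhindered allyl group and closes onto the 1,1-disubstituted olefin to give the trisubstituted cycloheptene (ring B), while the vinyl group on quaternary C1 is too hindered to initiate and could only form a four-membered ring with the allyl arm.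

Step 9
Reactants: 16 1-[(1S,2S,7S)-7-[(tert-butyldimethylsilyl)oxy]-2-ethenyl-2,5-dimethylcyclohept-4-en-1-yl]-2-methylpropan-1-one
Product: 17 1-[(1S,2R,7S)-2-acetyl-7-[(tert-butyldimethylsilyl)oxy]-2,5-dimethylcyclohept-4-en-1-yl]-2-methylpropan-1-one
Conditions: PdCl2 (15 mol%), CuCl (co-catalyst), O2 (1 atm), DMF/H2O 7:1, 23 °C
Reagents that add atoms: water O
Why: Tsuji–Wacker oxidation: Markovnikov hydroxypalladation of the only monosubstituted olefin converts the γ,δ-unsaturated ketone into the 1,4-diketone, the trisubstituted ring olefin and the silyl ether being inert under these conditions.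

Step 10
Reactants: 17 1-[(1S,2R,7S)-2-acetyl-7-[(tert-butyldimethylsilyl)oxy]-2,5-dimethylcyclohept-4-en-1-yl]-2-methylpropan-1-one
Product: 19 (3R,3aS,4S,8aR)-4-[(tert-butyldimethylsilyl)oxy]-3-hydroxy-6,8a-dimethyl-3-(propan-2-yl)-3,3a,4,5,8,8a-hexahydroazulen-1(2H)-one, via lithium enolate 18 (not isolated)
Conditions: LiN(i-Pr)2 (1.05 equiv), THF, −78 °C, then −40 °C; AcOH in THF, −78 °C
Reagents that add atoms: none
Why: LiN(i-Pr)2 removes a proton from the acetyl methyl group (C3), the least hindered α-position, and the lithium enolate adds to the C4 carbonyl of the isobutyryl group on C5, forming the C3–C4 bond and a lithium aldolate that is protonated cold. The closest known reaction type is the intramolecular aldol addition of 1,4-diketones that opens the classical cyclopentenone annulation, here halted at the 3-hydroxycyclopentanone. Ring A closes in a 5-(enolendo)-exo-trig mode (the enolate C2=C3 bond lies inside the new ring), a closure less easy than its six-membered counterpart but routine for 1,4-diketones and assisted here by the quaternary C1 and by the trans-diequatorial acetyl and isobutyryl groups on ring B. The new stereocentre C4 is set by C5: in the forming ring the isopropyl group takes the side of C5–H and the oxygen the side of the C5–C6 bond, which avoids eclipsing isopropyl with C6 and its silyloxy group, and any reversal of the aldolate should correct towards the same isomer. The step needs enolisation at C3 and not at C5 or the isopropyl methine, which kinetic deprotonation by a hindered amide at −78 °C secures; it also needs to stop at the aldol, which the lithium counter-ion, the low temperature and the acidic quench secure against dehydration and against β-elimination of the C6 silyloxy group. The trans ring fusion needs no control because C1 and C5 are already fixed.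

Step 11
Reactants: 19 (3R,3aS,4S,8aR)-4-[(tert-butyldimethylsilyl)oxy]-3-hydroxy-6,8a-dimethyl-3-(propan-2-yl)-3,3a,4,5,8,8a-hexahydroazulen-1(2H)-one
Product: 20 (1R,3R,3aS,4S,8aR)-4-[(tert-butyldimethylsilyl)oxy]-6,8a-dimethyl-3-(propan-2-yl)-1,2,3,3a,4,5,8,8a-octahydroazulene-1,3-diol
Conditions: NaBH4, CeCl3·7H2O, MeOH, −78 → −40 °C
Reagents that add atoms: none
Why: Luche-type borohydride reduction at low temperature and near-neutral pH (no retro-aldol): as with 17-oxo steroids, hydride should attack C2 from the ring face opposite the pseudo-axial angular methyl on C1, a face also free of the pseudo-axial C4 hydroxyl, so the new hydroxyl is cis to both (cis-1,3-diol, 2R); a boron chelate between C4–O and C2=O is geometrically impossible in the five-membered ring, so steric control is relied on.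

Step 12
Reactants: 20 (1R,3R,3aS,4S,8aR)-4-[(tert-butyldimethylsilyl)oxy]-6,8a-dimethyl-3-(propan-2-yl)-1,2,3,3a,4,5,8,8a-octahydroazulene-1,3-diol; 21 angelic acid, (2Z)-2-methylbut-2-enoic acid
Product: 23 (1R,3R,3aS,4S,8aR)-4-[(tert-butyldimethylsilyl)oxy]-3-hydroxy-6,8a-dimethyl-3-(propan-2-yl)-1,2,3,3a,4,5,8,8a-octahydroazulen-1-yl (2Z)-2-methylbut-2-enoate, via mixed anhydride 22 (not isolated)
Conditions: 21, 2,4,6-Cl3C6H2COCl, Et3N, toluene, 23 °C; then 20, 80 °C
Reagents that add atoms: none
Why: Yamaguchi-type esterification through the preformed mixed anhydride, run without a nucleophilic catalyst, is the established way to angelates without Z-to-E isomerisation to the tiglate; only the secondary C2 hydroxyl is acylated, the tertiary C4 hydroxyl being too hindered.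

Step 13
Reactants: 23 (1R,3R,3aS,4S,8aR)-4-[(tert-butyldimethylsilyl)oxy]-3-hydroxy-6,8a-dimethyl-3-(propan-2-yl)-1,2,3,3a,4,5,8,8a-octahydroazulen-1-yl (2Z)-2-methylbut-2-enoate
Product: 24 (1R,3R,3aS,4S,8aR)-3,4-dihydroxy-6,8a-dimethyl-3-(propan-2-yl)-1,2,3,3a,4,5,8,8a-octahydroazulen-1-yl (2Z)-2-methylbut-2-enoate
Conditions: HF·pyridine, pyridine/THF, 0 → 23 °C
Reagents that add atoms: none
Why: Fluoride cleavage of the Si–O bond with pyridine-buffered HF, weakly acidic conditions that should not cause acyl migration, angelate isomerisation or ionisation of the tertiary alcohol.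

Step 14
Reactants: 24 (1R,3R,3aS,4S,8aR)-3,4-dihydroxy-6,8a-dimethyl-3-(propan-2-yl)-1,2,3,3a,4,5,8,8a-octahydroazulen-1-yl (2Z)-2-methylbut-2-enoate; 25 4-methoxybenzoyl chloride
Product: 26 (1R,3R,3aS,4S,8aR)-3-hydroxy-6,8a-dimethyl-1-{[(2Z)-2-methylbut-2-enoyl]oxy}-3-(propan-2-yl)-1,2,3,3a,4,5,8,8a-octahydroazulen-4-yl 4-methoxybenzoate
Conditions: Et3N, DMAP (cat.), CH2Cl2, 23 °C
Reagents that add atoms: none
Why: DMAP-catalysed acyl transfer (Steglich-type) from the aroyl chloride to the secondary C6 hydroxyl; the tertiary C4 hydroxyl does not react, which completes the target.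

**Compound list**

1 | ethyl (3R)-4-chloro-3-hydroxybutanoate | CCOC(=O)C[C@@H](O)CCl | starting material
2 | ethyl 2-[(2R)-oxiran-2-yl]acetate | CCOC(=O)C[C@@H]1CO1 | intermediate
3 | isopropenylmagnesium bromide | C=C(C)[Mg]Br | starting material
4 | ethyl (3S)-3-hydroxy-5-methylhex-5-enoate | CCOC(=O)C[C@@H](O)CC(C)=C | intermediate
5 | pent-1-en-4-yne | C=CCC#C | starting material
6 | dimethyl[(1E)-2-methylpenta-1,4-dien-1-yl]alumane (formed in the flask) | C=CC/C(C)=C/[Al](C)C | intermediate
7 | (2E)-3-methylhexa-2,5-dien-1-ol | C=CC/C(C)=C/CO | intermediate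
8 | (2E)-3-methylhexa-2,5-dien-1-yl (3S)-3-hydroxy-5-methylhex-5-enoate | C=CC/C(C)=C/COC(=O)C[C@@H](O)CC(C)=C | intermediate
9 | dilithium alkoxide enolate of 8, C6 cis to the enolate O–Li (formed in the flask) | C=C(C)C[C@H](O[Li])/C=C(\O[Li])OC/C=C(\C)CC=C | intermediate
10 | (2S,3S)-3-hydroxy-5-methyl-2-[(3S)-3-methylhexa-1,5-dien-3-yl]hex-5-enoic acid | C=C[C@](C)(CC=C)[C@@H]([C@@H](O)CC(C)=C)C(O)=O | intermediate
11 | tert-butyldimethylsilyl (2S,3S)-3-[(tert-butyldimethylsilyl)oxy]-5-methyl-2-[(3S)-3-methylhexa-1,5-dien-3-yl]hex-5-enoate (formed in the flask) | C=C[C@](C)(CC=C)[C@@H]([C@@H](O[Si](C)(C)C(C)(C)C)CC(C)=C)C(=O)O[Si](C)(C)C(C)(C)C | intermediate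
12 | (2S,3S)-3-[(tert-butyldimethylsilyl)oxy]-5-methyl-2-[(3S)-3-methylhexa-1,5-dien-3-yl]hex-5-enoic acid | C=C[C@](C)(CC=C)[C@@H]([C@@H](O[Si](C)(C)C(C)(C)C)CC(C)=C)C(O)=O | intermediate
13 | isopropylmagnesium chloride | CC(C)[Mg]Cl | starting material
14 | (2S,3S)-3-[(tert-butyldimethylsilyl)oxy]-5-methyl-2-[(3S)-3-methylhexa-1,5-dien-3-yl]hex-5-enoyl chloride (formed in the flask) | C=C[C@](C)(CC=C)[C@@H]([C@@H](O[Si](C)(C)C(C)(C)C)CC(C)=C)C(Cl)=O | intermediate
15 | (4S,5S)-5-[(tert-butyldimethylsilyl)oxy]-2,7-dimethyl-4-[(3S)-3-methylhexa-1,5-dien-3-yl]oct-7-en-3-one | C=C[C@](C)(CC=C)[C@@H]([C@@H](O[Si](C)(C)C(C)(C)C)CC(C)=C)C(=O)C(C)C | intermediate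
16 | 1-[(1S,2S,7S)-7-[(tert-butyldimethylsilyl)oxy]-2-ethenyl-2,5-dimethylcyclohept-4-en-1-yl]-2-methylpropan-1-one | C=C[C@]1(C)CC=C(C)C[C@H](O[Si](C)(C)C(C)(C)C)[C@H]1C(=O)C(C)C | intermediate
17 | 1-[(1S,2R,7S)-2-acetyl-7-[(tert-butyldimethylsilyl)oxy]-2,5-dimethylcyclohept-4-en-1-yl]-2-methylpropan-1-one | CC(=O)[C@]1(C)CC=C(C)C[C@H](O[Si](C)(C)C(C)(C)C)[C@H]1C(=O)C(C)C | intermediate
18 | lithium enolate of the acetyl group of 17 (formed in the flask) | [Li]OC(=C)[C@]1(C)CC=C(C)C[C@H](O[Si](C)(C)C(C)(C)C)[C@H]1C(=O)C(C)C | intermediate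
19 | (3R,3aS,4S,8aR)-4-[(tert-butyldimethylsilyl)oxy]-3-hydroxy-6,8a-dimethyl-3-(propan-2-yl)-3,3a,4,5,8,8a-hexahydroazulen-1(2H)-one | O=C1C[C@@](O)(C(C)C)[C@@H]2[C@@H](O[Si](C)(C)C(C)(C)C)CC(C)=CC[C@]21C | intermediate
20 | (1R,3R,3aS,4S,8aR)-4-[(tert-butyldimethylsilyl)oxy]-6,8a-dimethyl-3-(propan-2-yl)-1,2,3,3a,4,5,8,8a-octahydroazulene-1,3-diol | O[C@@H]1C[C@@](O)(C(C)C)[C@@H]2[C@@H](O[Si](C)(C)C(C)(C)C)CC(C)=CC[C@]21C | intermediate
21 | angelic acid, (2Z)-2-methylbut-2-enoic acid | C/C=C(/C)C(=O)O | starting material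
22 | (2Z)-2-methylbut-2-enoic 2,4,6-trichlorobenzoic anhydride (formed in the flask) | C/C=C(/C)C(=O)OC(=O)c1c(Cl)cc(Cl)cc1Cl | intermediate
23 | (1R,3R,3aS,4S,8aR)-4-[(tert-butyldimethylsilyl)oxy]-3-hydroxy-6,8a-dimethyl-3-(propan-2-yl)-1,2,3,3a,4,5,8,8a-octahydroazulen-1-yl (2Z)-2-methylbut-2-enoate | C/C=C(/C)C(=O)O[C@@H]1C[C@@](O)(C(C)C)[C@@H]2[C@@H](O[Si](C)(C)C(C)(C)C)CC(C)=CC[C@]21C | intermediate
24 | (1R,3R,3aS,4S,8aR)-3,4-dihydroxy-6,8a-dimethyl-3-(propan-2-yl)-1,2,3,3a,4,5,8,8a-octahydroazulen-1-yl (2Z)-2-methylbut-2-enoate | C/C=C(/C)C(=O)O[C@@H]1C[C@@](O)(C(C)C)[C@@H]2[C@@H](O)CC(C)=CC[C@]21C | intermediate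
25 | 4-methoxybenzoyl chloride | COc1ccc(cc1)C(Cl)=O | starting material
26 | (1R,3R,3aS,4S,8aR)-3-hydroxy-6,8a-dimethyl-1-{[(2Z)-2-methylbut-2-enoyl]oxy}-3-(propan-2-yl)-1,2,3,3a,4,5,8,8a-octahydroazulen-4-yl 4-methoxybenzoate | C/C=C(/C)C(=O)O[C@@H]1C[C@@](O)(C(C)C)[C@@H]2[C@@H](OC(=O)c3ccc(OC)cc3)CC(C)=CC[C@]21C | target

**Step count and risks**

Total step count: 14 (each one-flask sequence counted as one step).
Longest linear sequence: 13 steps (from 1 through steps 1, 2 and 4 to 14); step 3 is the side branch.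

Steps most likely to fail:

1. Step 10. The 5-(enolendo) closure may be slow at the temperature where the kinetic enolate is regiostable. On warming, proton transfer could give the C5 enolate with β-elimination of the C6 silyloxy group, or the aldolate could revert or dehydrate. Fallback: starting from 17, the kinetic enolate is trapped (LiN(i-Pr)2, Me3SiCl, THF, −78 °C) as the trimethylsilyl enol ether of the acetyl group F1. Ring A is then closed by an intramolecular Mukaiyama aldol addition (TiCl4, CH2Cl2, −78 °C, aqueous work-up). This activates the C4 ketone with a Lewis acid instead of relying on a basic enolate, is not reversible under the conditions, forms the same C3–C4 bond and returns to the route at 19.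

2. Step 5. The lithium dianion may fragment (ketene loss) in competition with a rearrangement that has to build a quaternary centre, or incomplete chelation may erode enolate geometry and facial selectivity. Fallback: starting from 8, the hydroxyl is silylated (t-BuMe2SiCl, imidazole, DMF) to the silyl ether ester F2. Enolisation with LiN(i-Pr)2 in THF/DMPU and trapping with Me3SiCl should give the (Z)-trimethylsilyl ketene acetal F3 (C6 cis to OSiMe3), which is more stable than the lithium enolate. Heating to 50 °C effects the Ireland–Claisen rearrangement through the same chair to the trimethylsilyl ester F4, and aqueous acid hydrolyses it to 12, where the route is rejoined. The C1/C5 relation is still set by the chair; the C5/C6 relation then rests on acyclic 1,2-induction, and a minor diastereomer would be removed by chromatography at 12.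

3. Step 7. Acyl transfer at the carbonyl flanked by quaternary C1 and the silyloxy-bearing C6 may be sluggish, allowing ketene formation with loss of configuration at C5 or β-elimination. Fallback: starting from 12, LiAlH4 (Et2O, 0 °C) gives the primary alcohol F5 and Dess–Martin periodinane gives the aldehyde F6. The small aldehyde carbonyl should accept i-PrMgCl (with CeCl3, THF, −78 °C) to give the secondary alcohol F7 as a mixture of carbinol epimers. A second Dess–Martin oxidation returns to the route at 15.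

**Further compounds**

F1 | step 10 | 1-[(1S,2R,7S)-7-[(tert-butyldimethylsilyl)oxy]-2,5-dimethyl-2-{1-[(trimethylsilyl)oxy]ethenyl}cyclohept-4-en-1-yl]-2-methylpropan-1-one | C=C(O[Si](C)(C)C)[C@]1(C)CC=C(C)C[C@H](O[Si](C)(C)C(C)(C)C)[C@H]1C(=O)C(C)C
F2 | step 5 | (2E)-3-methylhexa-2,5-dien-1-yl (3S)-3-[(tert-butyldimethylsilyl)oxy]-5-methylhex-5-enoate | C=CC/C(C)=C/COC(=O)C[C@@H](O[Si](C)(C)C(C)(C)C)CC(C)=C
F3 | step 5 | (Z)-trimethylsilyl ketene acetal of F2 | C=C(C)C[C@H](O[Si](C)(C)C(C)(C)C)/C=C(\O[Si](C)(C)C)OC/C=C(\C)CC=C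
F4 | step 5 | trimethylsilyl (2S,3S)-3-[(tert-butyldimethylsilyl)oxy]-5-methyl-2-[(3S)-3-methylhexa-1,5-dien-3-yl]hex-5-enoate | C=C[C@](C)(CC=C)[C@@H]([C@@H](O[Si](C)(C)C(C)(C)C)CC(C)=C)C(=O)O[Si](C)(C)C
F5 | step 7 | (2R,3S)-3-[(tert-butyldimethylsilyl)oxy]-5-methyl-2-[(3S)-3-methylhexa-1,5-dien-3-yl]hex-5-en-1-ol | C=C[C@](C)(CC=C)[C@@H]([C@@H](O[Si](C)(C)C(C)(C)C)CC(C)=C)CO
F6 | step 7 | (2S,3S)-3-[(tert-butyldimethylsilyl)oxy]-5-methyl-2-[(3S)-3-methylhexa-1,5-dien-3-yl]hex-5-enal | C=C[C@](C)(CC=C)[C@@H]([C@@H](O[Si](C)(C)C(C)(C)C)CC(C)=C)C=O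
F7 | step 7 | (4R,5S)-5-[(tert-butyldimethylsilyl)oxy]-2,7-dimethyl-4-[(3S)-3-methylhexa-1,5-dien-3-yl]oct-7-en-3-ol, both C3 epimers | C=C[C@](C)(CC=C)[C@@H]([C@@H](O[Si](C)(C)C(C)(C)C)CC(C)=C)C(O)C(C)C
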